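**Retrosynthetic overview**
1. The target comes from its tetramethyl ether by BBr3 demethylation; there is no stereocentre to set.
2. Key disconnection: ring D and the 17-membered ring are opened together, back to an aryl ethynyl ether on the ring C oxygen and a 2-pyrone hung on ring A by a CH2CH2 chain (intramolecular Diels–Alder, then loss of CO2).
3. The pyrone is attached by B-alkyl Suzuki coupling of a ring A styrene with 3-bromo-2H-pyran-2-one; the ynol ether comes from the ring C phenol through a dichlorovinyl ether and is kept C-silylated across that hydroboration.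
4. The ring B–ring C bibenzyl is a second B-alkyl Suzuki coupling; the ring A–O–ring B ether is an Ullmann coupling.
5. Ring order: rings A, B and C are bought; ring D and the macrocycle form last, in one operation.

Assumption: the SMILES has no stereodescriptor and the molecule has no stereocentre (the large ring is taken to be conformationally mobile), so it is made as a single achiral compound without enantiocontrol.

**Route**

Step 1
Reactants: 1 3-iodo-4,5-dimethoxybenzaldehyde; 2 4-bromophenol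
Product: 3 3-(4-bromophenoxy)-4,5-dimethoxybenzaldehyde
Conditions: CuI (10 mol %), N,N-dimethylglycine hydrochloride (30 mol %), Cs2CO3, dioxane, 90 °C
Reagents that add atoms: none
Why: Ullmann-type diaryl ether coupling, in which the aryl iodide of 1 reacts far faster than the C–Br bond of the electron-rich phenoxide, so the bromide survives for step 5.

Step 2
Reactants: 3 3-(4-bromophenoxy)-4,5-dimethoxybenzaldehyde
Product: 4 1-(4-bromophenoxy)-5-ethenyl-2,3-dimethoxybenzene
Conditions: Ph3PCH3Br, KOtBu, THF, 0 °C to rt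
Reagents that add atoms: methyltriphenylphosphonium bromide, C[P+](c1ccccc1)(c1ccccc1)c1ccccc1.[Br-]
Why: Wittig methylenation of a non-enolisable aryl aldehyde gives the ring A styrene that later carries the pyrone.

Step 3
Reactants: 5 2-hydroxy-3,4-dimethoxybenzaldehyde
Product: 6 2-{[(E)-1,2-dichloroethenyl]oxy}-3,4-dimethoxybenzaldehyde
Conditions: trichloroethylene, K2CO3, DMF, 70 °C
Reagents that add atoms: trichloroethylene, ClC=C(Cl)Cl
Why: addition–elimination of the phenoxide on trichloroethylene (anti addition to dichloroacetylene formed in situ gives the E ether) is the first half of the dichlorovinyl ether route to aryl ynol ethers; the alkene geometry is lost in step 6.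

Step 4
Reactants: 6 2-{[(E)-1,2-dichloroethenyl]oxy}-3,4-dimethoxybenzaldehyde
Product: 7 2-{[(E)-1,2-dichloroethenyl]oxy}-1-ethenyl-3,4-dimethoxybenzene
Conditions: Ph3PCH3Br, KOtBu, THF, 0 °C to rt
Reagents that add atoms: methyltriphenylphosphonium bromide, C[P+](c1ccccc1)(c1ccccc1)c1ccccc1.[Br-]
Why: Wittig methylenation; the preformed ylide is too weak a base to eliminate HCl from the dichlorovinyl ether.

Step 5
Reactants: 7 2-{[(E)-1,2-dichloroethenyl]oxy}-1-ethenyl-3,4-dimethoxybenzene; 4 1-(4-bromophenoxy)-5-ethenyl-2,3-dimethoxybenzene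
Product: 9 1-{4-[2-(2-{[(E)-1,2-dichloroethenyl]oxy}-3,4-dimethoxyphenyl)ethyl]phenoxy}-5-ethenyl-2,3-dimethoxybenzene, via alkyl-9-BBN 8 (not isolated)
Conditions: 7 (1.3 equiv), 9-BBN (1.25 equiv), THF, rt; then 4, Pd(dppf)Cl2 (5 mol %), aq K3PO4, DMF, 60 °C
Reagents that add atoms: none
Why: anti-Markovnikov hydroboration of styrene 7 and B-alkyl Suzuki–Miyaura coupling with aryl bromide 4 build the ring B–ring C bibenzyl; all B–H is consumed before 4 is added, so its styrene stays intact.

Step 6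
Reactants: 9 1-{4-[2-(2-{[(E)-1,2-dichloroethenyl]oxy}-3,4-dimethoxyphenyl)ethyl]phenoxy}-5-ethenyl-2,3-dimethoxybenzene
Product: 12 {[6-(2-{4-[5-ethenyl-2,3-dimethoxyphenoxy]phenyl}ethyl)-2,3-dimethoxyphenoxy]ethynyl}tri(propan-2-yl)silane, via chloroalkynyl ether 10 (not isolated), via lithium acetylide 11 (not isolated)
Conditions: n-BuLi (2.2 equiv), Et2O, −78 °C; then iPr3SiOTf, −78 °C to 0 °C
Reagents that add atoms: triisopropylsilyl trifluoromethanesulfonate, CC(C)[Si](C(C)C)(C(C)C)OS(=O)(=O)C(F)(F)F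
Why: deprotonation and β-elimination give the chloroalkyne, Li–Cl exchange gives the lithium aryloxyacetylide and C-silylation caps it (dichlorovinyl ether route to ynol ethers); in Et2O at −78 °C this should outrun addition of n-BuLi to the electron-rich styrene, and the silyl cap shields the alkyne from 9-BBN in step 7.

Step 7
Reactants: 12 {[6-(2-{4-[5-ethenyl-2,3-dimethoxyphenoxy]phenyl}ethyl)-2,3-dimethoxyphenoxy]ethynyl}tri(propan-2-yl)silane; 13 3-bromo-2H-pyran-2-one
Product: 15 3-{2-[3-(4-{2-[3,4-dimethoxy-2-({[tri(propan-2-yl)silyl]ethynyl}oxy)phenyl]ethyl}phenoxy)-4,5-dimethoxyphenyl]ethyl}-2H-pyran-2-one, via alkyl-9-BBN 14 (not isolated)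
Conditions: 9-BBN (1.1 equiv), THF, rt; then 13, Pd(dppf)Cl2 (5 mol %), AsPh3 (10 mol %), Cs2CO3, DMF/THF/H2O, rt
Reagents that add atoms: none
Why: hydroboration of the remaining styrene (the hindered silyl alkyne is left alone) and room-temperature B-alkyl Suzuki–Miyaura coupling at the reactive vinylic C–Br bond of the bromopyrone, mild enough for the lactone.

Step 8
Reactants: 15 3-{2-[3-(4-{2-[3,4-dimethoxy-2-({[tri(propan-2-yl)silyl]ethynyl}oxy)phenyl]ethyl}phenoxy)-4,5-dimethoxyphenyl]ethyl}-2H-pyran-2-one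
Product: 16 3-{2-[3-(4-{2-[2-(ethynyloxy)-3,4-dimethoxyphenyl]ethyl}phenoxy)-4,5-dimethoxyphenyl]ethyl}-2H-pyran-2-one
Conditions: Bu4NF (1.1 equiv), AcOH (1.1 equiv), THF, −20 °C to 0 °C; quick filtration through Et3N-deactivated silica
Reagents that add atoms: none
Why: fluoride-induced protodesilylation of the C(sp)–Si bond, buffered with acetic acid so that the 2-pyrone survives; the terminal aryl ynol ether is used at once.

Step 9
Reactants: 16 3-{2-[3-(4-{2-[2-(ethynyloxy)-3,4-dimethoxyphenyl]ethyl}phenoxy)-4,5-dimethoxyphenyl]ethyl}-2H-pyran-2-one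
Product: 18 tetramethyl ether of the target (macrocycle with rings A to D and four OMe groups), via bridged lactone 17 (not isolated)
Conditions: o-dichlorobenzene (1 mM, syringe-pump addition), BHT, 150 °C
Reagents that add atoms: none
Why: Proposed new method: the electron-rich aryl ynol ether adds as an inverse-electron-demand dienophile across C3 and C6 of the 2-pyrone, its nucleophilic CH carbon bonding to the electrophilic C6 and its oxygen-bearing carbon to C3 (which carries the tether, so the ortho pattern of ring D and the 17-membered ring arise in the same bond-forming event), and bridged lactone 17 then loses CO2 by retro-Diels–Alder to give the benzene ring, which also removes its two transient stereocentres; the closest known reaction types are intramolecular 2-pyrone/alkyne Diels–Alder–CO2 extrusion macrocyclisations to cyclophanes and the intermolecular cycloadditions of 2-pyrones with ketene acetals and alkoxyalkynes that give aryl ethers.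

Step 10
Reactants: 18 tetramethyl ether of the target
Product: 20 target CNP0114693.0, via bis-bromodioxaborole 19 (not isolated)
Conditions: BBr3 (8 equiv), CH2Cl2, −78 °C to rt; then H2O (under argon)
Reagents that add atoms: none
Why: Lewis-acid ether cleavage (bromide attacks each O-methyl group in an SN2 step) gives the cyclic bromoborates of the two catechols, which water hydrolyses; diaryl ethers and bibenzyl bridges are inert to BBr3.

**Compound list**
1 | 3-iodo-4,5-dimethoxybenzaldehyde | O=Cc1cc(I)c(OC)c(OC)c1 | starting material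
2 | 4-bromophenol | Oc1ccc(Br)cc1 | starting material
3 | 3-(4-bromophenoxy)-4,5-dimethoxybenzaldehyde | O=Cc1cc(Oc2ccc(Br)cc2)c(OC)c(OC)c1 | intermediate
4 | 1-(4-bromophenoxy)-5-ethenyl-2,3-dimethoxybenzene | C=Cc1cc(Oc2ccc(Br)cc2)c(OC)c(OC)c1 | intermediate
5 | 2-hydroxy-3,4-dimethoxybenzaldehyde | O=Cc1ccc(OC)c(OC)c1O | starting material
6 | 2-{[(E)-1,2-dichloroethenyl]oxy}-3,4-dimethoxybenzaldehyde | O=Cc1ccc(OC)c(OC)c1O/C(Cl)=C\Cl | intermediate
7 | 2-{[(E)-1,2-dichloroethenyl]oxy}-1-ethenyl-3,4-dimethoxybenzene | C=Cc1ccc(OC)c(OC)c1O/C(Cl)=C\Cl | intermediate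
8 | 9-[2-(2-{[(E)-1,2-dichloroethenyl]oxy}-3,4-dimethoxyphenyl)ethyl]-9-borabicyclo[3.3.1]nonane (not isolated) | C1CCC2CCCC1B2CCc1ccc(OC)c(OC)c1O/C(Cl)=C\Cl | intermediate
9 | 1-{4-[2-(2-{[(E)-1,2-dichloroethenyl]oxy}-3,4-dimethoxyphenyl)ethyl]phenoxy}-5-ethenyl-2,3-dimethoxybenzene | C=Cc1cc(Oc2ccc(CCc3ccc(OC)c(OC)c3O/C(Cl)=C\Cl)cc2)c(OC)c(OC)c1 | intermediate
10 | 1-[4-(2-{2-[(chloroethynyl)oxy]-3,4-dimethoxyphenyl}ethyl)phenoxy]-5-ethenyl-2,3-dimethoxybenzene (not isolated) | C=Cc1cc(Oc2ccc(CCc3ccc(OC)c(OC)c3OC#CCl)cc2)c(OC)c(OC)c1 | intermediate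
11 | lithium acetylide of the ring C ynol ether, ArO–C≡C–Li with the rest as in 10 (not isolated) | C=Cc1cc(Oc2ccc(CCc3ccc(OC)c(OC)c3OC#C[Li])cc2)c(OC)c(OC)c1 | intermediate
12 | {[6-(2-{4-[5-ethenyl-2,3-dimethoxyphenoxy]phenyl}ethyl)-2,3-dimethoxyphenoxy]ethynyl}tri(propan-2-yl)silane | C=Cc1cc(Oc2ccc(CCc3ccc(OC)c(OC)c3OC#C[Si](C(C)C)(C(C)C)C(C)C)cc2)c(OC)c(OC)c1 | intermediate
13 | 3-bromo-2H-pyran-2-one | O=C1OC=CC=C1Br | starting material
14 | 9-{2-[3-(4-{2-[3,4-dimethoxy-2-({[tri(propan-2-yl)silyl]ethynyl}oxy)phenyl]ethyl}phenoxy)-4,5-dimethoxyphenyl]ethyl}-9-borabicyclo[3.3.1]nonane (not isolated) | C1CCC2CCCC1B2CCc1cc(Oc2ccc(CCc3ccc(OC)c(OC)c3OC#C[Si](C(C)C)(C(C)C)C(C)C)cc2)c(OC)c(OC)c1 | intermediate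
15 | 3-{2-[3-(4-{2-[3,4-dimethoxy-2-({[tri(propan-2-yl)silyl]ethynyl}oxy)phenyl]ethyl}phenoxy)-4,5-dimethoxyphenyl]ethyl}-2H-pyran-2-one | O=C1OC=CC=C1CCc1cc(Oc2ccc(CCc3ccc(OC)c(OC)c3OC#C[Si](C(C)C)(C(C)C)C(C)C)cc2)c(OC)c(OC)c1 | intermediate
16 | 3-{2-[3-(4-{2-[2-(ethynyloxy)-3,4-dimethoxyphenyl]ethyl}phenoxy)-4,5-dimethoxyphenyl]ethyl}-2H-pyran-2-one | O=C1OC=CC=C1CCc1cc(Oc2ccc(CCc3ccc(OC)c(OC)c3OC#C)cc2)c(OC)c(OC)c1 | intermediate
17 | bridged lactone: 2-oxabicyclo[2.2.2]octa-5,7-dien-3-one whose C4 bridgehead carries the CH2CH2–ring A chain and whose C8 carries the ring C oxygen, both tied into the 17-membered ring; racemic, one enantiomer drawn, the two bridgeheads being fixed relative to each other by the bicycle (not isolated) | O=C1O[C@H]2C=C[C@]1(CCc3cc(Oc4ccc(CCc5ccc(OC)c(OC)c5O6)cc4)c(OC)c(OC)c3)C6=C2 | intermediate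
18 | tetramethyl ether of the target: the 17-membered bis(bibenzyl) diether with OMe at both catechol positions of ring A and of ring C | COc1cc2cc(c1OC)Oc1ccc(cc1)CCc1ccc(OC)c(OC)c1Oc1ccccc1CC2 | intermediate
19 | bis(2-bromo-1,3,2-dioxaborole) of the target, each catechol bridged by B–Br (not isolated) | BrB1Oc3cc2cc(c3O1)Oc4ccc(cc4)CCc4ccc5OB(Br)Oc5c4Oc4ccccc4CC2 | intermediate
20 | CNP0114693.0, the macrocyclic bis(bibenzyl) with two catechols (achiral) | Oc1cc2cc(c1O)Oc1ccc(cc1)CCc1ccc(O)c(O)c1Oc1ccccc1CC2 | target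

**Step count and risks**
Total steps: 10. Longest linear sequence: 8 steps (from 1 through steps 1, 2, 5 to 10, or from 5 through steps 3 to 10).

The three steps most likely to fail:

Step 9 (macrocyclising cycloaddition). If 16 reacts too slowly for the ynol ether to survive, the diene is made more electron-poor with a bromine that is removed afterwards. The fallback sets out from 12 and comes back at 18. Alkylborane 14, made from 12 as in step 7, is coupled with 3,5-dibromo-2H-pyran-2-one at its more reactive C3–Br bond (Pd(dppf)Cl2, AsPh3, Cs2CO3, rt) to give the 5-bromopyrone silyl ynol ether F1. Bu4NF/AcOH gives the terminal ynol ether 5-bromopyrone F2. Heating at high dilution (about 110 °C) gives, through the bridged bromo lactone F3 and loss of CO2, the ring D bromide F4, with bromine para to the ether oxygen. Hydrogenolysis of the aryl bromide (H2, palladium on carbon, Et3N, EtOAc) returns 18.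

Step 7 (B-alkyl Suzuki coupling on the base-sensitive bromopyrone). If aqueous base destroys the pyrone or the coupling stalls, a base-free Negishi coupling is used instead. The fallback sets out from 12 and comes back at 15. Hydroboration of 12 with 9-BBN and oxidation with NaBO3 give the primary alcohol F5. Preformed Ph3P·I2 with imidazole gives the primary iodide F6. Zinc insertion (Zn dust, LiCl, THF) gives the alkylzinc iodide F7, which is coupled without isolation with 13 (Pd(dppf)Cl2, THF, rt) to give 15.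

Step 8 (fluoride desilylation next to a 2-pyrone, giving a fragile terminal ynol ether). If 16 cannot be obtained cleanly, the silyl group is carried through the ring-forming step and removed from the arene afterwards. The fallback sets out from 15 and comes back at 18. Heating 15 at high dilution (o-dichlorobenzene, 160–170 °C) gives, through the bridged silyl lactone F8 and loss of CO2, the ring D silane F9, with the silyl group ortho to the ether oxygen. Ipso-protodesilylation of this oxygen-activated aryl silane (CF3CO2H, CH2Cl2, with a little CF3SO3H if needed) returns 18.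

**Further compounds**
F1 | step 9 | 5-bromo-3-{2-[3-(4-{2-[3,4-dimethoxy-2-({[tri(propan-2-yl)silyl]ethynyl}oxy)phenyl]ethyl}phenoxy)-4,5-dimethoxyphenyl]ethyl}-2H-pyran-2-one | O=C1OC=C(Br)C=C1CCc1cc(Oc2ccc(CCc3ccc(OC)c(OC)c3OC#C[Si](C(C)C)(C(C)C)C(C)C)cc2)c(OC)c(OC)c1
F2 | step 9 | 5-bromo-3-{2-[3-(4-{2-[2-(ethynyloxy)-3,4-dimethoxyphenyl]ethyl}phenoxy)-4,5-dimethoxyphenyl]ethyl}-2H-pyran-2-one | O=C1OC=C(Br)C=C1CCc1cc(Oc2ccc(CCc3ccc(OC)c(OC)c3OC#C)cc2)c(OC)c(OC)c1
F3 | step 9 | bridged bromo lactone, as 17 with Br on C6 of the bicycle (racemic, one enantiomer drawn, not isolated) | O=C1O[C@H]2C(Br)=C[C@]1(CCc3cc(Oc4ccc(CCc5ccc(OC)c(OC)c5O6)cc4)c(OC)c(OC)c3)C6=C2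
F4 | step 9 | ring D bromide of 18 (Br para to the ring D ether oxygen) | COc1cc2cc(c1OC)Oc1ccc(cc1)CCc1ccc(OC)c(OC)c1Oc1ccc(Br)cc1CC2
F5 | step 7 | 2-[3-(4-{2-[3,4-dimethoxy-2-({[tri(propan-2-yl)silyl]ethynyl}oxy)phenyl]ethyl}phenoxy)-4,5-dimethoxyphenyl]ethan-1-ol | OCCc1cc(Oc2ccc(CCc3ccc(OC)c(OC)c3OC#C[Si](C(C)C)(C(C)C)C(C)C)cc2)c(OC)c(OC)c1
F6 | step 7 | the corresponding primary iodide, 1-(2-iodoethyl) in place of 1-(2-hydroxyethyl) | ICCc1cc(Oc2ccc(CCc3ccc(OC)c(OC)c3OC#C[Si](C(C)C)(C(C)C)C(C)C)cc2)c(OC)c(OC)c1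
F7 | step 7 | the corresponding alkylzinc iodide (not isolated) | I[Zn]CCc1cc(Oc2ccc(CCc3ccc(OC)c(OC)c3OC#C[Si](C(C)C)(C(C)C)C(C)C)cc2)c(OC)c(OC)c1
F8 | step 8 | bridged silyl lactone, as 17 with tri(propan-2-yl)silyl on C7 of the bicycle (racemic, one enantiomer drawn, not isolated) | O=C1O[C@H]2C=C[C@]1(CCc3cc(Oc4ccc(CCc5ccc(OC)c(OC)c5O6)cc4)c(OC)c(OC)c3)C6=C2[Si](C(C)C)(C(C)C)C(C)C
F9 | step 8 | ring D silane of 18 (tri(propan-2-yl)silyl ortho to the ring D ether oxygen) | COc1cc2cc(c1OC)Oc1ccc(cc1)CCc1ccc(OC)c(OC)c1Oc1c(cccc1CC2)[Si](C(C)C)(C(C)C)C(C)C
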